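## Retrosynthetic overview
1. The target comes from a (3R,4R)-3,4-epoxychroman by hydride delivery to benzylic C4. That epoxide comes from a 2,2-dimethyl-2H-chromene by catalyst-controlled epoxidation of its only cis, conjugated alkene. The alcohol never arises from a prenyl epoxide, so the two C5 units do not compete.
2. The pyran ring (C4–C4a and O1–C2 bonds together) comes from symmetric 4-prenylpinosylvin and prenal, through a dearomatised ortho-quinone methide and oxa-6π closure. The prenyl group blocks the carbon between the oxygens, and the two remaining OH/CH pairs are equivalent, so only one regioisomer can form.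
3. 4-Prenylpinosylvin comes from pinosylvin and prenol (C-allylation between the two OH groups). Pinosylvin comes from styrene and 5-bromoresorcinol (Heck).
4. Ring order: both benzene rings are bought, the pyran ring is formed in step 3, and an oxirane is fused to it in step 4 and opened in step 5.

Assumption: the SMILES is read as (3R) at the carbinol carbon and E at the stilbene. Styrene, 5-bromoresorcinol, prenol and prenal are taken as commercial. All stilbenes are handled with exclusion of light.

## Route

Step 1
Reactants: 1 styrene; 2 5-bromoresorcinol (5-bromobenzene-1,3-diol)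
Product: 3 pinosylvin [(E)-5-(2-phenylethenyl)benzene-1,3-diol]
Conditions: Pd(OAc)2 (2 mol %), P(o-tol)3 (6 mol %), Et3N (3 equiv), DMF, 100 °C, 16 h
Reagents that add atoms: none
Why: Mizoroki–Heck reaction in which zerovalent palladium formed in situ inserts into the C–Br bond (not deactivated, since both OH groups are meta to it), styrene inserts with the aryl group going to its terminal carbon, and syn β-hydride elimination gives only the E-stilbene, the free phenols being tolerated under these amine-base conditions.

Step 2
Reactants: 3 pinosylvin; 4 prenol (3-methylbut-2-en-1-ol)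
Product: 5 4-prenylpinosylvin [2-(3-methylbut-2-en-1-yl)-5-[(E)-2-phenylethenyl]benzene-1,3-diol]
Conditions: 4 (1.5 equiv), acidic alumina (Al2O3, 2 g per mmol), 1,2-dichloroethane, reflux, 12–24 h
Reagents that add atoms: none
Why: Alumina-templated Friedel–Crafts ortho-allylation in which both phenolic OH groups bind to the acidic Al2O3 surface beside the ionising prenol, so the prenyl unit is delivered through its primary terminus to the carbon between the two oxygens, which keeps the molecule symmetric and avoids both O-alkylation and the soluble strong acid that would cyclise the product to a chroman.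

Step 3
Reactants: 5 4-prenylpinosylvin; 6 prenal (3-methylbut-2-enal)
Product: 9 2,2-dimethyl-8-(3-methylbut-2-en-1-yl)-5-[(E)-2-phenylethenyl]-2H-chromen-7-yl acetate, via ortho-quinone methide 7 (not isolated), via chromenol 8 (not isolated)
Conditions: 6 (1.1 equiv, slow addition), ethylenediammonium diacetate (20 mol %), toluene, reflux, Dean–Stark, 8 h; then rt, Ac2O (3 equiv), Et3N (4 equiv), DMAP (5 mol %), 2 h
Reagents that add atoms: acetic anhydride, CC(=O)OC(C)=O
Why: Formal [3+3] chromene annulation (amine-salt-catalysed Knoevenagel-type condensation followed by oxa-6π electrocyclisation) in which the iminium ion of 6 is attacked by one of the two equivalent free ring carbons of 5, loss of the amine gives the dearomatised dienone 7, and ring closure onto its carbonyl oxygen rearomatises it to 8, so the symmetry is broken with only one possible regiochemistry, the added crowding around the styryl group slows a second annulation, the remaining phenol is capped in the same flask by DMAP-catalysed acetylation, and no stereocentre is formed.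

Step 4
Reactants: 9 chromenyl acetate
Product: 10 (3R,4R)-3,4-epoxy-2,2-dimethyl-8-(3-methylbut-2-en-1-yl)-5-[(E)-2-phenylethenyl]-3,4-dihydro-2H-chromen-7-yl acetate (cis-fused oxirane)
Conditions: (R,R)-(salen)MnCl [(R,R)-N,N′-bis(3,5-di-tert-butylsalicylidene)cyclohexane-1,2-diaminomanganese chloride, C36H52ClMnN2O2] (5 mol %), NMO (5 equiv), mCPBA (1.2 equiv, in portions), CH2Cl2, −78 °C, 2 h; cold aq. NaOH/Na2S2O3 wash; short plug of basic Al2O3
Reagents that add atoms: mCPBA (3-chloroperoxybenzoic acid), OOC(=O)c1cccc(Cl)c1
Why: Jacobsen–Katsuki epoxidation in which the oxomanganese species (pentavalent manganese) reacts far faster with the cis, aryl-conjugated C3=C4 bond than with the isolated trisubstituted prenyl alkene or the trans-stilbene, the NMO-buffered peracid shows no background epoxidation at −78 °C, and side-on approach over the (R,R)-diamine backbone delivers oxygen to the face that gives the (3R,4R)-epoxide, as is the rule for 2,2-dimethylchromenes, which sets the C3 stereocentre of the target.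

Step 5
Reactants: 10 (3R,4R)-epoxychromanyl acetate
Product: 12 (3R)-2,2-dimethyl-8-(3-methylbut-2-en-1-yl)-5-[(E)-2-phenylethenyl]-3,4-dihydro-2H-chromene-3,7-diol (target CNP0198286.1), via phenoxide epoxide 11 (not isolated)
Conditions: LiAlH4 (2 equiv), THF, 0 °C to rt, 2 h; then H2O, aq. KNaC4H4O6 (Rochelle salt)
Reagents that add atoms: none
Why: Hydride reduction in which LiAlH4 first cleaves the aryl acetate and then opens the oxirane by SN2-type attack at benzylic C4, which is activated by the para phenoxide and the ring oxygen while C3 is neopentyl, so the C3–O bond is never broken and the R configuration is retained, and the stilbene and prenyl alkenes are inert to the reagent.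

## Compound list
1 | styrene | C=Cc1ccccc1 | starting material
2 | 5-bromoresorcinol | Oc1cc(O)cc(Br)c1 | starting material
3 | pinosylvin, (E)-5-(2-phenylethenyl)benzene-1,3-diol | Oc1cc(O)cc(/C=C/c2ccccc2)c1 | intermediate
4 | prenol, 3-methylbut-2-en-1-ol | CC(C)=CCO | starting material
5 | 4-prenylpinosylvin, 2-(3-methylbut-2-en-1-yl)-5-[(E)-2-phenylethenyl]benzene-1,3-diol | CC(C)=CCc1c(O)cc(/C=C/c2ccccc2)cc1O | intermediate
6 | prenal, 3-methylbut-2-enal | CC(C)=CC=O | starting material
7 | ortho-quinone methide (not isolated, exocyclic alkene geometry not fixed), 3-hydroxy-2-(3-methylbut-2-en-1-yl)-6-(3-methylbut-2-en-1-ylidene)-5-[(E)-2-phenylethenyl]cyclohexa-2,4-dien-1-one | CC(C)=CCC1=C(O)C=C(/C=C/c2ccccc2)C(=CC=C(C)C)C1=O | intermediate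
8 | chromenol (not isolated), 2,2-dimethyl-8-(3-methylbut-2-en-1-yl)-5-[(E)-2-phenylethenyl]-2H-chromen-7-ol | CC(C)=CCc1c(O)cc(/C=C/c2ccccc2)c2c1OC(C)(C)C=C2 | intermediate
9 | 2,2-dimethyl-8-(3-methylbut-2-en-1-yl)-5-[(E)-2-phenylethenyl]-2H-chromen-7-yl acetate | CC(C)=CCc1c(OC(C)=O)cc(/C=C/c2ccccc2)c2c1OC(C)(C)C=C2 | intermediate
10 | (3R,4R)-3,4-epoxy-2,2-dimethyl-8-(3-methylbut-2-en-1-yl)-5-[(E)-2-phenylethenyl]chroman-7-yl acetate | CC(C)=CCc1c(OC(C)=O)cc(/C=C/c2ccccc2)c2c1OC(C)(C)[C@@H]3O[C@H]23 | intermediate
11 | (3R,4R)-3,4-epoxy-2,2-dimethyl-8-(3-methylbut-2-en-1-yl)-5-[(E)-2-phenylethenyl]chroman-7-ol, present as its lithium/aluminium phenoxide (not isolated) | CC(C)=CCc1c(O)cc(/C=C/c2ccccc2)c2c1OC(C)(C)[C@@H]3O[C@H]23 | intermediate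
12 | (3R)-2,2-dimethyl-8-(3-methylbut-2-en-1-yl)-5-[(E)-2-phenylethenyl]-3,4-dihydro-2H-chromene-3,7-diol | CC(C)=CCc1c(O)cc(/C=C/c2ccccc2)c2c1OC(C)(C)[C@H](O)C2 | target

## Step count
Total step count: 5.
Longest linear sequence: 5 (2 → 3 → 5 → 9 → 10 → 12).

## Steps most likely to fail

**Step 3 (annulation).**
- Risk: the C–C bond must form at the ring carbon next to the styryl group. Chromenol 8 still has one free OH/CH pair, so a bis-chromene can form, and the mono-adduct yield is expected to be only 50–65 %. Unreacted 5 returns as its diacetate.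
- Fallback: it sets out from 5 and comes back at 8. It makes the C–O bond first instead of the C–C bond.
- Mono-O-alkylation of 5 with 3-chloro-3-methylbut-1-yne (CuCl2 cat., DBU, MeCN, 0 °C) gives 2-(3-methylbut-2-en-1-yl)-3-[(2-methylbut-3-yn-2-yl)oxy]-5-[(E)-2-phenylethenyl]phenol F1.
- Heating this ether in N,N-diethylaniline or o-xylene at 140–180 °C triggers an aromatic propargyl Claisen rearrangement to the only free ortho carbon. Enolisation, 1,5-hydrogen shift and oxa-6π closure then give 8, which is acetylated as in step 3 to 9.

**Step 4 (epoxidation).**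
- Risk: the styryl group peri to C4 may lower the rate and ee, and a slow reaction gives the prenyl alkene time to be oxidised.
- Fallback: it sets out from 10 of whatever ee and comes back at 12. It moves the stereo-determining event from alkene oxidation to ketone reduction.
- Meinwald rearrangement of 10 (InCl3 cat., THF, rt) proceeds by benzylic C4–O ionisation and 1,2-hydride shift. It gives the achiral ketone 2,2-dimethyl-8-(3-methylbut-2-en-1-yl)-3-oxo-5-[(E)-2-phenylethenyl]chroman-7-yl acetate F2.
- Corey–Bakshi–Shibata reduction uses (S)-2-methyl-CBS-oxazaborolidine and catecholborane in toluene at −78 °C, where the alkenes are not hydroborated. It distinguishes the tertiary C2 from the CH2 at C4 and gives (3R)-3-hydroxy-2,2-dimethyl-8-(3-methylbut-2-en-1-yl)-5-[(E)-2-phenylethenyl]chroman-7-yl acetate F3.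
- K2CO3 in MeOH then gives 12.

**Step 2 (C4 prenylation).**
- Risk: attack at C2, double prenylation, or partial cyclisation to a chroman would spoil the symmetric precursor.
- Fallback: it sets out from 3 and comes back at 5. It replaces electrophilic substitution by directed ortho-metalation.
- MOMCl and i-Pr2NEt in CH2Cl2 give (E)-3,5-bis(methoxymethoxy)stilbene F4.
- n-BuLi in THF at −20 to 0 °C lithiates the carbon flanked by both OMOM groups. Prenyl bromide then gives (E)-3,5-bis(methoxymethoxy)-4-(3-methylbut-2-en-1-yl)stilbene F5.
- Catalytic HCl in MeOH at 40 °C releases 5.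

## Further compounds
F1 | step 3 | 2-(3-methylbut-2-en-1-yl)-3-[(2-methylbut-3-yn-2-yl)oxy]-5-[(E)-2-phenylethenyl]phenol | C#CC(C)(C)Oc1cc(/C=C/c2ccccc2)cc(O)c1CC=C(C)C
F2 | step 4 | 2,2-dimethyl-8-(3-methylbut-2-en-1-yl)-3-oxo-5-[(E)-2-phenylethenyl]chroman-7-yl acetate | CC(C)=CCc1c(OC(C)=O)cc(/C=C/c2ccccc2)c2c1OC(C)(C)C(=O)C2
F3 | step 4 | (3R)-3-hydroxy-2,2-dimethyl-8-(3-methylbut-2-en-1-yl)-5-[(E)-2-phenylethenyl]chroman-7-yl acetate | CC(C)=CCc1c(OC(C)=O)cc(/C=C/c2ccccc2)c2c1OC(C)(C)[C@H](O)C2
F4 | step 2 | (E)-3,5-bis(methoxymethoxy)stilbene | COCOc1cc(OCOC)cc(/C=C/c2ccccc2)c1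
F5 | step 2 | (E)-3,5-bis(methoxymethoxy)-4-(3-methylbut-2-en-1-yl)stilbene | COCOc1cc(/C=C/c2ccccc2)cc(OCOC)c1CC=C(C)C
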